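Pyran ring B is disconnected last: target 17 goes back to bis-phenol 13 and prenal 14 by a formal [3+3] annulation (ortho-hydroxyalkylation, then oxa-6π electrocyclisation) that makes C4–C4a and O1–C2 of the chromene in one operation.
Enabling feature: ring A of 13 is a 3-methoxy-4-alkylphenol whose free O–H on C1 and unsubstituted C6–H (ortho to that OH, para to the C3 methoxy) act as a 1,3-O,C-dinucleophile toward the 1,3-dielectrophile 14. The only other phenol (C6–OH of the benzofuran) is hydrogen-bonded to the C5 acetyl and has only the crowded C7 free.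
13 goes back to iodoresorcinol ketone 10 and (S,E)-enyne 8: Sonogashira coupling with 5-endo-dig closure builds furan ring C.
8 goes back to styrene 3, ethylene and methacrolein: asymmetric hydrovinylation sets the (S) benzylic centre, cross-metathesis sets the (E)-trisubstituted alkene, Colvin homologation gives the alkyne.
Ring order: benzene rings A and D are bought; furan ring C is closed in step 7; pyran ring B is closed in step 9.

Key step: step 9

Remark: in step 3 the antipode of the chiral ligand is taken that delivers the (S)-alkene; both antipodes are accessible and the sense of induction is to be confirmed on the first run.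

Step 1
Reactants: 1 4-hydroxy-2-methoxybenzaldehyde
Product: 2 2-methoxy-4-[(triisopropylsilyl)oxy]benzaldehyde
Conditions: TIPSCl, imidazole, DMF, rt
Reagents that add atoms: triisopropylsilyl chloride, CC(C)[Si](Cl)(C(C)C)C(C)C
Why: Imidazole-promoted O-silylation of the phenol; the bulky aryl TIPS ether should survive the ylide, nickel, ruthenium and organolithium steps that follow.

Step 2
Reactants: 2 2-methoxy-4-[(triisopropylsilyl)oxy]benzaldehyde
Product: 3 (4-ethenyl-3-methoxyphenoxy)triisopropylsilane
Conditions: Ph3PCH3Br, KOtBu, THF, 0 °C to rt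
Reagents that add atoms: methyltriphenylphosphonium bromide, C[P+](c1ccccc1)(c1ccccc1)c1ccccc1.[Br-]
Why: Wittig methylenation of an aryl aldehyde should give the vinylarene needed for hydrovinylation; the product is used without storage because electron-rich styrenes polymerise.

Step 3
Reactants: 3 (4-ethenyl-3-methoxyphenoxy)triisopropylsilane; 4 ethylene
Product: 5 {4-[(2S)-but-3-en-2-yl]-3-methoxyphenoxy}triisopropylsilane
Conditions: [(C3H5)NiBr]2 (cat.), BINOL-derived phosphoramidite with a bis(1-phenylethyl)amine unit (cat.), NaB[3,5-(CF3)2C6H3]4 (cat.), ethylene (1 atm), CH2Cl2, −78 °C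
Reagents that add atoms: none
Why: Nickel-catalysed asymmetric hydrovinylation: a cationic nickel hydride adds to the vinylarene to give an η3-benzyl nickel species, ethylene inserts and β-hydride elimination releases the 3-arylbut-1-ene; the chiral phosphoramidite selects the face of the styrene that receives the hydride and so sets the (S) benzylic centre.

Step 4
Reactants: 5 {4-[(2S)-but-3-en-2-yl]-3-methoxyphenoxy}triisopropylsilane; 6 methacrolein (2-methylprop-2-enal)
Product: 7 (2E,4S)-4-{2-methoxy-4-[(triisopropylsilyl)oxy]phenyl}-2-methylpent-2-enal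
Conditions: second-generation Hoveyda–Grubbs catalyst (cat.), 1,4-benzoquinone (cat.), excess 6, CH2Cl2, 40 °C
Reagents that add atoms: none
Why: Olefin cross-metathesis of a terminal alkene with a 1,1-disubstituted electron-poor alkene should give the thermodynamically preferred (E)-trisubstituted enal; the stereocentre is not involved, and benzoquinone is added to suppress ruthenium hydride migration of the double bond.

Step 5
Reactants: 7 (2E,4S)-4-{2-methoxy-4-[(triisopropylsilyl)oxy]phenyl}-2-methylpent-2-enal
Product: 8 {3-methoxy-4-[(2S,3E)-4-methylhex-3-en-5-yn-2-yl]phenoxy}triisopropylsilane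
Conditions: TMSCHN2, n-BuLi, THF, −78 °C; then 7, −78 to 0 °C; H2O quench
Reagents that add atoms: trimethylsilyldiazomethane, C[Si](C)(C)C=[N+]=[N-]
Why: Colvin rearrangement (one-carbon aldehyde-to-alkyne homologation): lithiated trimethylsilyldiazomethane adds 1,2 to the enal at low temperature, and loss of silanolate and N2 with a 1,2-hydrogen shift should give the terminal enyne without touching the alkene geometry or the (S) centre.

Step 6
Reactants: 9 1-(2,4-dihydroxyphenyl)ethanone
Product: 10 1-(2,4-dihydroxy-5-iodophenyl)ethanone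
Conditions: ICl (1 equiv), AcOH, rt
Reagents that add atoms: iodine monochloride, ClI
Why: Electrophilic aromatic iodination; C5 is ortho to the 4-OH, para to the 2-OH and less hindered than C3 between the two hydroxyls, so the 5-iodide should predominate, and one equivalent of ICl limits di-iodination.

Step 7
Reactants: 8 {3-methoxy-4-[(2S,3E)-4-methylhex-3-en-5-yn-2-yl]phenoxy}triisopropylsilane; 10 1-(2,4-dihydroxy-5-iodophenyl)ethanone
Product: 12 1-{6-hydroxy-2-[(2E,4S)-4-{2-methoxy-4-[(triisopropylsilyl)oxy]phenyl}pent-2-en-2-yl]-1-benzofuran-5-yl}ethanone, via ortho-alkynylphenol 11 (not isolated)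
Conditions: PdCl2(PPh3)2 (cat.), CuI (cat.), Et3N, DMF, 60 °C, argon
Reagents that add atoms: none
Why: Sonogashira coupling at the aryl iodide, followed in the same pot by metal-promoted 5-endo-dig addition of the adjacent 4-OH to the alkyne (tandem heteroannulation of ortho-iodophenols), should close furan ring C with the alkenyl group on C2; the 2-OH is chelated to the acetyl and meta to the alkyne, so it cannot compete.

Step 8
Reactants: 12 1-{6-hydroxy-2-[(2E,4S)-4-{2-methoxy-4-[(triisopropylsilyl)oxy]phenyl}pent-2-en-2-yl]-1-benzofuran-5-yl}ethanone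
Product: 13 1-{6-hydroxy-2-[(2E,4S)-4-(4-hydroxy-2-methoxyphenyl)pent-2-en-2-yl]-1-benzofuran-5-yl}ethanone
Conditions: Bu4NF, AcOH (1:1), THF, 0 °C
Reagents that add atoms: none
Why: Fluoride-mediated cleavage of the aryl silyl ether; the acetic acid buffer keeps the medium non-basic and nothing else in the molecule is fluoride-labile.

Step 9
Reactants: 13 1-{6-hydroxy-2-[(2E,4S)-4-(4-hydroxy-2-methoxyphenyl)pent-2-en-2-yl]-1-benzofuran-5-yl}ethanone; 14 3-methylbut-2-enal (prenal)
Product: 17 1-{6-hydroxy-2-[(2E,4S)-4-(7-methoxy-2,2-dimethyl-2H-chromen-6-yl)pent-2-en-2-yl]-1-benzofuran-5-yl}ethanone (the target), via benzodioxaborin 15 (not isolated), via ortho-quinone methide 16 (not isolated)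
Conditions: PhB(OH)2 (1.5 equiv), AcOH, toluene, reflux, Dean–Stark trap; aqueous work-up
Reagents that add atoms: none
Why: PhB(OH)2 esterifies the free ring-A hydroxyl (O on C1, the future O1) and binds the aldehyde of 14, so that ring-A carbon C6 (the future C4a) adds to the carbonyl carbon through a six-membered transition state to give dioxaborin 15; at reflux 15 expels PhBO to give ortho-quinone methide 16, whose 1-oxatriene O=C1–C6=CH–CH=CMe2 undergoes thermal disrotatory oxa-6π electrocyclisation, which forms the O1–C2 bond, closes pyran ring B and restores the aromaticity of ring A. The closest known reaction type is the boronic acid mediated chromenylation of phenols with α,β-unsaturated aldehydes (formal [3+3] annulation: ortho-hydroxyalkylation, dehydration, 6π electrocyclisation), which is established for 3-alkoxyphenols and 3-methylbut-2-enal. No new stereocentre remains in the product, because C2 carries two methyl groups and the carbinol carbon of 15 becomes sp2 in 16; the existing (S) centre lies outside the reacting π system and should not be epimerised by acetic acid. Site selectivity on ring A should favour C6 (para to the methoxy group, next to C5–H) over C2, which is squeezed between the hydroxyl and the methoxy group. Chemoselectivity between the two phenols rests on the benzofuran C6–OH being locked in a hydrogen bond to the C5 acetyl on an acceptor-substituted ring with only C7, flanked by two oxygens, free, so with 14 kept near stoichiometric ring A should react first. The boron tether delivers the carbonyl carbon (1,2-addition) and the gem-dimethyl terminus of 14 blocks conjugate addition, so chroman by-products are not expected.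

Compound list
1 | 4-hydroxy-2-methoxybenzaldehyde | COc1cc(O)ccc1C=O | starting material
2 | 2-methoxy-4-[(triisopropylsilyl)oxy]benzaldehyde | COc1cc(O[Si](C(C)C)(C(C)C)C(C)C)ccc1C=O | intermediate
3 | (4-ethenyl-3-methoxyphenoxy)triisopropylsilane | COc1cc(O[Si](C(C)C)(C(C)C)C(C)C)ccc1C=C | intermediate
4 | ethylene | C=C | starting material
5 | {4-[(2S)-but-3-en-2-yl]-3-methoxyphenoxy}triisopropylsilane | COc1cc(O[Si](C(C)C)(C(C)C)C(C)C)ccc1[C@@H](C)C=C | intermediate
6 | methacrolein (2-methylprop-2-enal) | CC(=C)C=O | starting material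
7 | (2E,4S)-4-{2-methoxy-4-[(triisopropylsilyl)oxy]phenyl}-2-methylpent-2-enal | COc1cc(O[Si](C(C)C)(C(C)C)C(C)C)ccc1[C@@H](C)/C=C(\C)C=O | intermediate
8 | {3-methoxy-4-[(2S,3E)-4-methylhex-3-en-5-yn-2-yl]phenoxy}triisopropylsilane | COc1cc(O[Si](C(C)C)(C(C)C)C(C)C)ccc1[C@@H](C)/C=C(\C)C#C | intermediate
9 | 1-(2,4-dihydroxyphenyl)ethanone | CC(=O)c1ccc(O)cc1O | starting material
10 | 1-(2,4-dihydroxy-5-iodophenyl)ethanone | CC(=O)c1cc(I)c(O)cc1O | intermediate
11 | ortho-alkynylphenol (not isolated): 1-{2,4-dihydroxy-5-[(3E,5S)-5-{2-methoxy-4-[(triisopropylsilyl)oxy]phenyl}-3-methylhex-3-en-1-yn-1-yl]phenyl}ethanone | COc1cc(O[Si](C(C)C)(C(C)C)C(C)C)ccc1[C@@H](C)/C=C(\C)C#Cc1cc(C(C)=O)c(O)cc1O | intermediate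
12 | 1-{6-hydroxy-2-[(2E,4S)-4-{2-methoxy-4-[(triisopropylsilyl)oxy]phenyl}pent-2-en-2-yl]-1-benzofuran-5-yl}ethanone | COc1cc(O[Si](C(C)C)(C(C)C)C(C)C)ccc1[C@@H](C)/C=C(\C)c1cc2cc(C(C)=O)c(O)cc2o1 | intermediate
13 | 1-{6-hydroxy-2-[(2E,4S)-4-(4-hydroxy-2-methoxyphenyl)pent-2-en-2-yl]-1-benzofuran-5-yl}ethanone | COc1cc(O)ccc1[C@@H](C)/C=C(\C)c1cc2cc(C(C)=O)c(O)cc2o1 | intermediate
14 | 3-methylbut-2-enal (prenal) | CC(C)=CC=O | starting material
15 | benzodioxaborin (not isolated, both epimers at the carbinol carbon): 1-{6-hydroxy-2-[(2E,4S)-4-[7-methoxy-4-(2-methylprop-1-en-1-yl)-2-phenyl-4H-1,3,2-benzodioxaborinin-6-yl]pent-2-en-2-yl]-1-benzofuran-5-yl}ethanone | COc1cc2c(cc1[C@@H](C)/C=C(\C)c1cc3cc(C(C)=O)c(O)cc3o1)C(C=C(C)C)OB(c1ccccc1)O2 | intermediate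
16 | ortho-quinone methide (not isolated, exocyclic geometry not fixed): 4-[(2S,3E)-4-(5-acetyl-6-hydroxy-1-benzofuran-2-yl)pent-3-en-2-yl]-3-methoxy-6-(3-methylbut-2-en-1-ylidene)cyclohexa-2,4-dien-1-one | COC1=CC(=O)C(=CC=C(C)C)C=C1[C@@H](C)/C=C(\C)c1cc2cc(C(C)=O)c(O)cc2o1 | intermediate
17 | 1-{6-hydroxy-2-[(2E,4S)-4-(7-methoxy-2,2-dimethyl-2H-chromen-6-yl)pent-2-en-2-yl]-1-benzofuran-5-yl}ethanone | COc1cc2c(cc1[C@@H](C)/C=C(\C)c1cc3cc(C(C)=O)c(O)cc3o1)C=CC(C)(C)O2 | target

Total step count: 9. Longest linear sequence: 8 steps (1 → 2 → 3 → 5 → 7 → 8 → 12 → 13 → 17); step 6 is a one-step side branch.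

Steps most likely to fail

Step 9 (key step). The risk is loss of chemoselectivity between the two phenols (competing hydroxyalkylation at C7 of the benzofuran or at C2 of ring A), together with acid-promoted migration of the trisubstituted alkene during prolonged heating. The fallback builds ring B before ring C, so that the annulation runs on a mono-phenol. It sets out from 8. Buffered Bu4NF/AcOH in THF should give 3-methoxy-4-[(2S,3E)-4-methylhex-3-en-5-yn-2-yl]phenol F1. The same PhB(OH)2/AcOH annulation with 14 in refluxing toluene should then give 7-methoxy-2,2-dimethyl-6-[(2S,3E)-4-methylhex-3-en-5-yn-2-yl]-2H-chromene F2. Sonogashira coupling of F2 with 10 (PdCl2(PPh3)2, CuI, Et3N, DMF, 60 °C) should give the ortho-alkynylphenol 1-{2,4-dihydroxy-5-[(3E,5S)-5-(7-methoxy-2,2-dimethyl-2H-chromen-6-yl)-3-methylhex-3-en-1-yn-1-yl]phenyl}ethanone F3, which cyclises in the same pot. The fallback comes back to the route at 17.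

Step 3. The risks are cationic oligomerisation of the electron-rich styrene, migration of the new double bond into conjugation with ring A, and poor facial selectivity caused by the ortho-methoxy group. The fallback is a copper-catalysed asymmetric allylic alkylation and sets out from 2. Horner–Wadsworth–Emmons olefination with triethyl phosphonoacetate and NaH in THF should give ethyl (2E)-3-{2-methoxy-4-[(triisopropylsilyl)oxy]phenyl}prop-2-enoate F4. Reduction with i-Bu2AlH in CH2Cl2 at −78 °C should give (2E)-3-{2-methoxy-4-[(triisopropylsilyl)oxy]phenyl}prop-2-en-1-ol F5. PBr3 in Et2O at −20 °C should give {4-[(1E)-3-bromoprop-1-en-1-yl]-3-methoxyphenoxy}triisopropylsilane F6, which is used at once. SN2'-selective substitution with MeMgBr under CuBr·SMe2/Taniaphos catalysis (antipode chosen for the S product) in CH2Cl2 at −78 °C should give 5, where the route is rejoined.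

Step 4. The risks are sluggish metathesis of the allylically branched alkene, ruthenium hydride migration of the double bond toward ring A (which would erase the stereocentre) and incomplete E selectivity. The fallback replaces metathesis by oxidative cleavage and Wittig olefination and sets out from 5. OsO4 (cat.), NaIO4 and 2,6-lutidine in dioxane–water should give (2R)-2-{2-methoxy-4-[(triisopropylsilyl)oxy]phenyl}propanal F7; the spatial arrangement is unchanged and only the descriptor changes with the priority order. F7 is treated without delay with the stabilised ylide 2-(triphenylphosphoranylidene)propanal in toluene at 60 °C, which should give the (E)-enal 7, where the route is rejoined.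

Further compounds
F1 | step 9 | 3-methoxy-4-[(2S,3E)-4-methylhex-3-en-5-yn-2-yl]phenol | COc1cc(O)ccc1[C@@H](C)/C=C(\C)C#C
F2 | step 9 | 7-methoxy-2,2-dimethyl-6-[(2S,3E)-4-methylhex-3-en-5-yn-2-yl]-2H-chromene | COc1cc2c(cc1[C@@H](C)/C=C(\C)C#C)C=CC(C)(C)O2
F3 | step 9 | 1-{2,4-dihydroxy-5-[(3E,5S)-5-(7-methoxy-2,2-dimethyl-2H-chromen-6-yl)-3-methylhex-3-en-1-yn-1-yl]phenyl}ethanone | COc1cc2c(cc1[C@@H](C)/C=C(\C)C#Cc1cc(C(C)=O)c(O)cc1O)C=CC(C)(C)O2
F4 | step 3 | ethyl (2E)-3-{2-methoxy-4-[(triisopropylsilyl)oxy]phenyl}prop-2-enoate | CCOC(=O)/C=C/c1ccc(O[Si](C(C)C)(C(C)C)C(C)C)cc1OC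
F5 | step 3 | (2E)-3-{2-methoxy-4-[(triisopropylsilyl)oxy]phenyl}prop-2-en-1-ol | OC/C=C/c1ccc(O[Si](C(C)C)(C(C)C)C(C)C)cc1OC
F6 | step 3 | {4-[(1E)-3-bromoprop-1-en-1-yl]-3-methoxyphenoxy}triisopropylsilane | BrC/C=C/c1ccc(O[Si](C(C)C)(C(C)C)C(C)C)cc1OC
F7 | step 4 | (2R)-2-{2-methoxy-4-[(triisopropylsilyl)oxy]phenyl}propanal | COc1cc(O[Si](C(C)C)(C(C)C)C(C)C)ccc1[C@@H](C)C=O
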